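**Plan**
1. Cuts (unit 1 = flavanone with unprimed atoms, unit 2 = flavanone with double-primed atoms): the three benzyl ethers; C2''–C1''' of unit 2 (aryl added to a chromone); C2–C3 and O1–C8a of ring C of unit 1 together in one annulation; the diaryl ether at O–C4' (SNAr on 4-fluorobenzaldehyde); the C6''–O bond (para-hydroxylation of a phenol).
2. Forward: a 2'-hydroxyacetophenone is hydroxylated, O-arylated and closed to a 6-aryloxychromone that carries the ring B aldehyde of unit 1; the annulation with an o-fluoroaryl enolsilane builds ring C of unit 1; aryl addition to the chromone completes unit 2; hydrogenolysis frees the three phenols.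
3. Enabling feature: C8a of ring A is ortho to the C4 ketone, so with fluorine on C8a the array C3=C4(OSi)–C4a=C8a–F is a benzo-fused Danishefsky-type diene (C3 nucleophilic, C8a a vinylogous acyl fluoride), and the ring B aldehyde supplies C2=O1 across its two ends.
4. Stereochemistry: C2 comes from the catalyst-controlled aldol event of the annulation; C2'' comes from ligand-controlled conjugate addition. The two are set independently, so stereochemical leakage appears as diastereomers that can be removed.

Key step: step 7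

Assumption: the facial sense of both chiral catalysts is taken by analogy with simple aryl aldehydes and chromones (Si-face aldol with the D-tryptophan-derived oxazaborolidinone, 2S product with (R)-t-BuPyOx); if a model run shows the opposite sense, the antipodal catalyst is used.

**Step 1**
Reactants: 1 2',6'-dihydroxy-4'-methoxyacetophenone
Product: 2 1-[2-(benzyloxy)-6-hydroxy-4-methoxyphenyl]ethan-1-one
Conditions: BnBr (1.05 equiv), K2CO3, acetone, reflux
Reagents that add atoms: benzyl bromide BrCc1ccccc1
Why: Williamson etherification of one of two equivalent phenols; the remaining OH is hydrogen-bonded to the ketone and should resist a second alkylation.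

**Step 2**
Reactants: 2 1-[2-(benzyloxy)-6-hydroxy-4-methoxyphenyl]ethan-1-one
Product: 4 1-[2-(benzyloxy)-3,6-dihydroxy-4-methoxyphenyl]ethan-1-one, via aryl sulfate potassium salt 3 (not isolated)
Conditions: K2S2O8, aq NaOH, pyridine, 0 → 20 °C; then aq HCl, 85 °C
Reagents that add atoms: potassium peroxodisulfate [K+].[K+].[O-]S(=O)(=O)OOS(=O)(=O)[O-]
Why: Elbs persulfate oxidation, in which the phenoxide attacks the peroxide oxygen through its free para carbon (between OBn and OMe) and the aryl sulfate is then hydrolysed by acid.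

**Step 3**
Reactants: 4 1-[2-(benzyloxy)-3,6-dihydroxy-4-methoxyphenyl]ethan-1-one; 5 4-fluorobenzaldehyde
Product: 6 4-[3-acetyl-2-(benzyloxy)-4-hydroxy-6-methoxyphenoxy]benzaldehyde
Conditions: 5 (1.05 equiv), K2CO3 (2.5 equiv), degassed DMF, 100 °C, Ar
Reagents that add atoms: none
Why: SNAr on the para-formyl-activated aryl fluoride by the non-chelated phenoxide; the other phenoxide is conjugated and hydrogen-bonded to the acetyl group and should be much less nucleophilic, and carbonate should not enolise the hindered methyl ketone.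

**Step 4**
Reactants: 6 4-[3-acetyl-2-(benzyloxy)-4-hydroxy-6-methoxyphenoxy]benzaldehyde
Product: 8 4-{[5-(benzyloxy)-7-methoxy-4-oxo-4H-chromen-6-yl]oxy}benzaldehyde, via enaminone 7 (not isolated)
Conditions: Me2NCH(OMe)2 (3 equiv), toluene, 95 °C; evaporate; then conc. HCl, CH2Cl2, 20 °C
Reagents that add atoms: N,N-dimethylformamide dimethyl acetal COC(OC)N(C)C
Why: enaminone formation at the methyl ketone followed by acid-promoted addition–elimination of the ortho phenol (loss of dimethylamine) is the standard chromone synthesis; the aryl aldehyde has no alpha hydrogen and should be inert.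

**Step 5**
Reactants: 9 2',6'-difluoro-4'-methoxyacetophenone
Product: 10 1-[2-(benzyloxy)-6-fluoro-4-methoxyphenyl]ethan-1-one
Conditions: BnOH (1.05 equiv), KOtBu (1.1 equiv), THF, 0 → 20 °C
Reagents that add atoms: benzyl alcohol OCc1ccccc1
Why: SNAr ortho to the acetyl group on one of two equivalent fluorines; the alkoxy group introduced deactivates the ring towards a second substitution.

**Step 6**
Reactants: 10 1-[2-(benzyloxy)-6-fluoro-4-methoxyphenyl]ethan-1-one
Product: 11 ({1-[2-(benzyloxy)-6-fluoro-4-methoxyphenyl]ethenyl}oxy)trimethylsilane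
Conditions: TMSOTf (1.2 equiv), Et3N (1.5 equiv), CH2Cl2, 0 °C; pentane extraction, used without chromatography
Reagents that add atoms: trimethylsilyl trifluoromethanesulfonate C[Si](C)(C)OS(=O)(=O)C(F)(F)F
Why: soft enolisation and O-silylation of an aryl methyl ketone with a single enolisable position.

**Step 7**
Reactants: 8 4-{[5-(benzyloxy)-7-methoxy-4-oxo-4H-chromen-6-yl]oxy}benzaldehyde; 11 ({1-[2-(benzyloxy)-6-fluoro-4-methoxyphenyl]ethenyl}oxy)trimethylsilane
Product: 13 (2S)-5-(benzyloxy)-2-(4-{[5-(benzyloxy)-7-methoxy-4-oxo-4H-chromen-6-yl]oxy}phenyl)-7-methoxy-2,3-dihydro-4H-chromen-4-one, via silyl aldol ether 12 (not isolated)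
Conditions: 8 (1.1 equiv), 11 (1.0 equiv), (4R)-2-butyl-4-(1H-indol-3-ylmethyl)-3-tosyl-1,3,2-oxazaborolidin-5-one [from N-tosyl-D-tryptophan and BuB(OH)2] (30 mol%), EtCN, −78 °C; then Bu4N[Ph3SiF2] (50 mol%), THF, −78 → 0 °C
Reagents that add atoms: none
Why: Proposed new method: the boron Lewis acid binds the formyl oxygen of 8 and the enolsilane terminus of 11 (future C3) adds to the Si face of the aldehyde with silyl transfer to the aldolate oxygen, giving 12 (C2–C3 bond); fluoride then removes the silyl group and the alkoxide (future O1) attacks the fluorine-bearing ring A carbon ortho to the ketone (future C8a) through a Meisenheimer adduct, and the fluoride expelled desilylates the next molecule of 12, so the closure runs as a chain without stoichiometric base. The closest known reaction types are the oxazaborolidinone-catalysed Mukaiyama aldol of acetophenone enolsilanes with aromatic aldehydes, the aldol–cyclisation course of Danishefsky-diene annulations to 2,3-dihydro-4H-pyran-4-ones, and fluoride-catalysed SNAr etherification of activated aryl fluorides by silyl ethers; their combination on an o-fluoroaryl ketone to give a flavanone is the new element. Ring C closes by a 6-endo-trig addition–elimination on the C8a=C4a–C4=O vinylogous acyl fluoride (six-membered Meisenheimer transition state, rearomatisation by loss of fluoride). C2 is set by the chiral catalyst in the aldol event (reagent control, Si-face attack gives 3S in 12) and is carried into 13 with retention because the SNAr step breaks no bond at C2. The step needs aldehyde-over-chromone selectivity (the formyl group is the only unhindered, strongly electrophilic carbonyl at −78 °C, whereas C2 of the chromone would need pyrylium-type activation) and cyclisation faster than retro-aldol or E1cB loss of the oxygen (the ortho-acyl group activates C8a, the oxygen sits 1,6 to it, the medium is cold and aprotic, and 11 is the limiting partner so that fluoride releases no free enolate).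

**Step 8**
Reactants: 13 (2S)-5-(benzyloxy)-2-(4-{[5-(benzyloxy)-7-methoxy-4-oxo-4H-chromen-6-yl]oxy}phenyl)-7-methoxy-2,3-dihydro-4H-chromen-4-one; 14 [4-(benzyloxy)phenyl]boronic acid
Product: 15 (2S)-5-(benzyloxy)-2-[4-({(2S)-5-(benzyloxy)-2-[4-(benzyloxy)phenyl]-7-methoxy-4-oxo-3,4-dihydro-2H-chromen-6-yl}oxy)phenyl]-7-methoxy-2,3-dihydro-4H-chromen-4-one
Conditions: 14 (2 equiv), Pd(OCOCF3)2 (10 mol%), (R)-t-BuPyOx (12 mol%), NH4PF6 (30 mol%), H2O (5 equiv), ClCH2CH2Cl, 60 °C
Reagents that add atoms: none
Why: palladium-catalysed asymmetric conjugate addition of an arylboronic acid to a chromone (transmetalation to cationic divalent palladium, ligand-controlled syn-carbopalladation of C2''=C3'' that sets C2'' as S, protonolysis of the palladium enolate by water); the base-free medium should leave the flavanone of unit 1 untouched.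

**Step 9**
Reactants: 15 (2S)-5-(benzyloxy)-2-[4-({(2S)-5-(benzyloxy)-2-[4-(benzyloxy)phenyl]-7-methoxy-4-oxo-3,4-dihydro-2H-chromen-6-yl}oxy)phenyl]-7-methoxy-2,3-dihydro-4H-chromen-4-one
Product: 16 7,7''-di-O-methyltetrahydrohinokiflavone, (2S)-5-hydroxy-2-(4-{[(2S)-5-hydroxy-2-(4-hydroxyphenyl)-7-methoxy-4-oxo-3,4-dihydro-2H-chromen-6-yl]oxy}phenyl)-7-methoxy-2,3-dihydro-4H-chromen-4-one
Conditions: H2 (1 atm), 10% Pd/C, EtOAc–MeOH, 20 °C
Reagents that add atoms: none
Why: hydrogenolysis of three aryl benzyl ethers under neutral conditions, which should spare the methyl ethers, the diaryl ether and both base-sensitive C2 centres.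

**Compound list**
1 | 2',6'-dihydroxy-4'-methoxyacetophenone | CC(=O)c1c(O)cc(OC)cc1O | starting material
2 | 1-[2-(benzyloxy)-6-hydroxy-4-methoxyphenyl]ethan-1-one | CC(=O)c1c(O)cc(OC)cc1OCc1ccccc1 | intermediate
3 | potassium 3-acetyl-2-(benzyloxy)-4-hydroxy-6-methoxyphenyl sulfate | CC(=O)c1c(O)cc(OC)c(OS(=O)(=O)[O-])c1OCc1ccccc1.[K+] | intermediate
4 | 1-[2-(benzyloxy)-3,6-dihydroxy-4-methoxyphenyl]ethan-1-one | CC(=O)c1c(O)cc(OC)c(O)c1OCc1ccccc1 | intermediate
5 | 4-fluorobenzaldehyde | O=Cc1ccc(F)cc1 | starting material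
6 | 4-[3-acetyl-2-(benzyloxy)-4-hydroxy-6-methoxyphenoxy]benzaldehyde | CC(=O)c1c(O)cc(OC)c(Oc2ccc(C=O)cc2)c1OCc1ccccc1 | intermediate
7 | 4-{2-(benzyloxy)-3-[(2E)-3-(dimethylamino)prop-2-enoyl]-4-hydroxy-6-methoxyphenoxy}benzaldehyde | CN(C)/C=C/C(=O)c1c(O)cc(OC)c(Oc2ccc(C=O)cc2)c1OCc1ccccc1 | intermediate
8 | 4-{[5-(benzyloxy)-7-methoxy-4-oxo-4H-chromen-6-yl]oxy}benzaldehyde | O=Cc1ccc(Oc2c(OC)cc3occc(=O)c3c2OCc2ccccc2)cc1 | intermediate
9 | 2',6'-difluoro-4'-methoxyacetophenone | CC(=O)c1c(F)cc(OC)cc1F | starting material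
10 | 1-[2-(benzyloxy)-6-fluoro-4-methoxyphenyl]ethan-1-one | CC(=O)c1c(F)cc(OC)cc1OCc1ccccc1 | intermediate
11 | ({1-[2-(benzyloxy)-6-fluoro-4-methoxyphenyl]ethenyl}oxy)trimethylsilane | C=C(O[Si](C)(C)C)c1c(F)cc(OC)cc1OCc1ccccc1 | intermediate
12 | (3S)-1-[2-(benzyloxy)-6-fluoro-4-methoxyphenyl]-3-(4-{[5-(benzyloxy)-7-methoxy-4-oxo-4H-chromen-6-yl]oxy}phenyl)-3-[(trimethylsilyl)oxy]propan-1-one | C[Si](C)(C)O[C@@H](CC(=O)c1c(F)cc(OC)cc1OCc1ccccc1)c1ccc(Oc2c(OC)cc3occc(=O)c3c2OCc2ccccc2)cc1 | intermediate
13 | (2S)-5-(benzyloxy)-2-(4-{[5-(benzyloxy)-7-methoxy-4-oxo-4H-chromen-6-yl]oxy}phenyl)-7-methoxy-2,3-dihydro-4H-chromen-4-one | COc1cc(OCc2ccccc2)c2c(c1)O[C@H](c1ccc(Oc3c(OC)cc4occc(=O)c4c3OCc3ccccc3)cc1)CC2=O | intermediate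
14 | [4-(benzyloxy)phenyl]boronic acid | OB(O)c1ccc(OCc2ccccc2)cc1 | starting material
15 | (2S)-5-(benzyloxy)-2-[4-({(2S)-5-(benzyloxy)-2-[4-(benzyloxy)phenyl]-7-methoxy-4-oxo-3,4-dihydro-2H-chromen-6-yl}oxy)phenyl]-7-methoxy-2,3-dihydro-4H-chromen-4-one | COc1cc(OCc2ccccc2)c2c(c1)O[C@H](c1ccc(Oc3c(OC)cc4c(c3OCc3ccccc3)C(=O)C[C@@H](c3ccc(OCc5ccccc5)cc3)O4)cc1)CC2=O | intermediate
16 | 7,7''-di-O-methyltetrahydrohinokiflavone | COc1cc(O)c2c(c1)O[C@H](c1ccc(Oc3c(OC)cc4c(c3O)C(=O)C[C@@H](c3ccc(O)cc3)O4)cc1)CC2=O | target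

**Step count and risks**
Total steps: 9. Longest linear sequence: 7 (steps 1–4 and 7–9; steps 5 and 6 make the second fragment).

Steps most likely to fail:

1. Step 7. After desilylation the alkoxide may fragment by retro-aldol or be lost by E1cB elimination before it reaches C8a, which would erode the C2 configuration or give a chalcone. The boron catalyst may also be held by the chromone carbonyl so that the aldol stalls. The fallback uses known chemistry and closes ring C through O1–C2 by SN2 displacement instead of O1–C8a by SNAr; it sets out from 2 and 8 and comes back at 13. Compound 2 is silylated twice (TMSOTf 2.4 equiv, Et3N, CH2Cl2, 0 °C) to ({1-[2-(benzyloxy)-4-methoxy-6-[(trimethylsilyl)oxy]phenyl]ethenyl}oxy)trimethylsilane F1. A Mukaiyama aldol of F1 with 8 under the antipodal (4S) oxazaborolidinone from N-tosyl-L-tryptophan (EtCN, −78 °C, opposite facial sense) should give the bis-silylated (3R)-aldol adduct F2. Dilute HCl in THF removes both silyl groups to give (3R)-1-[2-(benzyloxy)-6-hydroxy-4-methoxyphenyl]-3-hydroxy-3-(4-{[5-(benzyloxy)-7-methoxy-4-oxo-4H-chromen-6-yl]oxy}phenyl)propan-1-one F3. An intramolecular Mitsunobu etherification (PPh3, DIAD, THF, 0 °C) then joins the chelated phenol oxygen to the carbinol carbon with inversion and should deliver (2S)-13.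

2. Step 8. Carbopalladation of the electron-rich, peri-substituted chromone may be slow, so that protodeboronation of 14 outruns addition and conversion or facial selectivity is poor. The fallback gives up catalyst control; it sets out from 13 and comes back at 15. An achiral catalyst of Pd(OCOCF3)2 and 2,2'-bipyridine (NH4PF6, H2O, ClCH2CH2Cl, 60–80 °C, higher loading, since no selectivity depends on the ligand) should give 15 together with its C2'' epimer, the (2S,2''R)-tribenzyl ether F4. Because C2 is already fixed the two are diastereomers, and they are separated by preparative HPLC on a polysaccharide chiral stationary phase; 15 goes on to step 9.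

3. Step 3. The chelated phenoxide may be arylated instead of the hindered one, the hydroquinone dianion may be oxidised to a quinone by traces of air, or the methyl ketone may condense with the aldehyde at 100 °C. The fallback closes the pyranone first, so that neither a hydroquinone nor a methyl ketone is present when the ether is made; it sets out from 4, replaces steps 3 and 4, and comes back at 8. Claisen formylation of 4 (HCO2Et, NaH, THF, 0 → 20 °C) gives 3-[2-(benzyloxy)-3,6-dihydroxy-4-methoxyphenyl]-3-oxopropanal F5. Acid cyclodehydration (HCl, AcOH, 20 °C) gives 5-(benzyloxy)-6-hydroxy-7-methoxy-4H-chromen-4-one F6. A Chan–Lam coupling of F6 with (4-formylphenyl)boronic acid (Cu(OAc)2 20 mol%, pyridine, 4 Å molecular sieves, CH2Cl2, O2 1 atm, 20 °C) should then give 8.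

**Further compounds**
F1 | step 7 | ({1-[2-(benzyloxy)-4-methoxy-6-[(trimethylsilyl)oxy]phenyl]ethenyl}oxy)trimethylsilane | C=C(O[Si](C)(C)C)c1c(O[Si](C)(C)C)cc(OC)cc1OCc1ccccc1
F2 | step 7 | (3R)-1-{2-(benzyloxy)-4-methoxy-6-[(trimethylsilyl)oxy]phenyl}-3-(4-{[5-(benzyloxy)-7-methoxy-4-oxo-4H-chromen-6-yl]oxy}phenyl)-3-[(trimethylsilyl)oxy]propan-1-one | C[Si](C)(C)O[C@H](CC(=O)c1c(O[Si](C)(C)C)cc(OC)cc1OCc1ccccc1)c1ccc(Oc2c(OC)cc3occc(=O)c3c2OCc2ccccc2)cc1
F3 | step 7 | (3R)-1-[2-(benzyloxy)-6-hydroxy-4-methoxyphenyl]-3-hydroxy-3-(4-{[5-(benzyloxy)-7-methoxy-4-oxo-4H-chromen-6-yl]oxy}phenyl)propan-1-one | O[C@H](CC(=O)c1c(O)cc(OC)cc1OCc1ccccc1)c1ccc(Oc2c(OC)cc3occc(=O)c3c2OCc2ccccc2)cc1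
F4 | step 8 | (2S)-5-(benzyloxy)-2-[4-({(2R)-5-(benzyloxy)-2-[4-(benzyloxy)phenyl]-7-methoxy-4-oxo-3,4-dihydro-2H-chromen-6-yl}oxy)phenyl]-7-methoxy-2,3-dihydro-4H-chromen-4-one | COc1cc(OCc2ccccc2)c2c(c1)O[C@H](c1ccc(Oc3c(OC)cc4c(c3OCc3ccccc3)C(=O)C[C@H](c3ccc(OCc5ccccc5)cc3)O4)cc1)CC2=O
F5 | step 3 | 3-[2-(benzyloxy)-3,6-dihydroxy-4-methoxyphenyl]-3-oxopropanal | O=CCC(=O)c1c(O)cc(OC)c(O)c1OCc1ccccc1
F6 | step 3 | 5-(benzyloxy)-6-hydroxy-7-methoxy-4H-chromen-4-one | COc1cc2occc(=O)c2c(OCc2ccccc2)c1O
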